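**Retrosynthetic overview**
- Target ⇒ 5-pentadecylresorcinol: disconnect the aryl C–O bond of the acetate. In the forward direction a direct C–H acetoxylation brings oxygen and acetyl in together, so the three oxygens never have to be told apart.
- 5-Pentadecylresorcinol ⇒ 1,3-bis(benzyloxy)-5-(pentadec-1-enyl)benzene: one-pot alkene hydrogenation and double O-debenzylation.
- Alkene ⇒ 3,5-bis(benzyloxy)benzaldehyde + tetradecyltriphenylphosphonium bromide (Wittig olefination builds the C15 chain).
- Rings: the benzene ring is bought; no ring is formed and there is no stereocentre.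

Assumption: the target has no stereocentre and no stereogenic double bond, so it is one achiral compound and needs no enantiocontrol; 4-nitroperoxybenzoic acid is taken as a catalogue reagent.

**Step 1**
Reactants: 1 3,5-bis(benzyloxy)benzaldehyde; 2 tetradecyltriphenylphosphonium bromide
Product: 4 (Z)-1,3-bis(benzyloxy)-5-(pentadec-1-en-1-yl)benzene, via tetradecylidenetriphenylphosphorane 3 (not isolated)
Conditions: 2 (1.15 equiv), NaN(SiMe3)2 (1.1 equiv), THF, 0 °C, 30 min; then 1, −78 °C → rt, 3 h
Reagents that add atoms: none
Why: Wittig olefination of a non-enolisable aromatic aldehyde with an unstabilised ylide under salt-free conditions is dependable and Z-selective; the alkene geometry is of no consequence because the double bond is saturated in step 2, and no stereocentre is formed.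

**Step 2**
Reactants: 4 (Z)-1,3-bis(benzyloxy)-5-(pentadec-1-en-1-yl)benzene
Product: 7 5-pentadecylbenzene-1,3-diol, via 1,3-bis(benzyloxy)-5-pentadecylbenzene 5 (not isolated), via 3-(benzyloxy)-5-pentadecylphenol 6 (not isolated)
Conditions: H2 (1 atm), 10% Pd/C, EtOAc–EtOH 1:1, rt, 16 h
Reagents that add atoms: none
Why: Heterogeneous catalytic hydrogenation over Pd/C saturates the styrene-type alkene and in the same pot hydrogenolyses both benzyl aryl ethers to toluene; nothing else is reducible and no stereocentre is created.

**Step 3**
Reactants: 7 5-pentadecylbenzene-1,3-diol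
Product: 8 2,4-dihydroxy-6-pentadecylphenyl acetate
Conditions: 4-O2NC6H4CO3H (1.05 equiv), AcOH (1.1 equiv), DCC (1.0 equiv), CH2Cl2, −10 °C, 1 h (mixed peroxide made in the flask, kept in solution); then 7 (1.0 equiv) in (CF3)2CHOH, −30 → 0 °C, 2–4 h; pH 6 NaH2PO4/Na2HPO4 wash, SiO2
Reagents that add atoms: acetyl 4-nitrobenzoyl peroxide CC(=O)OOC(=O)c1ccc(cc1)[N+](=O)[O-] (made in the flask), formed from acetic acid CC(=O)O and 4-nitroperoxybenzoic acid O=C(OO)c1ccc(cc1)[N+](=O)[O-]
Why: Proposed new method: electrophilic C–H acetoxylation of a free resorcinol by a leaving-group-biased mixed diacyl peroxide — C4 of 7 (para to one OH and ortho to the other, the carbon where acyl, formyl, halogen and diazonium electrophiles enter 5-alkylresorcinols) attacks the peroxide oxygen that carries the acetyl group in an SN2-type displacement on oxygen, the O–O bond breaking toward the better leaving group 4-nitrobenzoate (acid pKa about 3.4 against 4.8 for acetate) with hydrogen-bond activation by (CF3)2CHOH, and loss of the ring proton from the σ-complex gives the aryl acetate directly, so the C–O bond is made with the acetyl already on the one oxygen that selective acylation of the triol could not reach; the acetoxy group deactivates 8 toward a second transfer, resorcinols are strong carbon nucleophiles yet poor one-electron donors, and the acidic base-free medium suppresses acetyl migration to the neighbouring OH; the closest known reaction types are the ortho-benzoyloxylation of phenols by dibenzoyl peroxide, the Elbs persulfate oxidation and arene oxygenation by phthaloyl peroxide in fluorinated alcohols, none of which delivers an acetate or has been run on a free alkylresorcinol.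

**Compound list**
1 | 3,5-bis(benzyloxy)benzaldehyde | O=Cc1cc(OCc2ccccc2)cc(OCc2ccccc2)c1 | starting material
2 | tetradecyltriphenylphosphonium bromide | CCCCCCCCCCCCCC[P+](c1ccccc1)(c1ccccc1)c1ccccc1.[Br-] | starting material
3 | tetradecylidenetriphenylphosphorane | CCCCCCCCCCCCCC=P(c1ccccc1)(c1ccccc1)c1ccccc1 | intermediate (not isolated)
4 | (Z)-1,3-bis(benzyloxy)-5-(pentadec-1-en-1-yl)benzene | CCCCCCCCCCCCC/C=C\c1cc(OCc2ccccc2)cc(OCc2ccccc2)c1 | intermediate
5 | 1,3-bis(benzyloxy)-5-pentadecylbenzene | CCCCCCCCCCCCCCCc1cc(OCc2ccccc2)cc(OCc2ccccc2)c1 | intermediate (not isolated)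
6 | 3-(benzyloxy)-5-pentadecylphenol | CCCCCCCCCCCCCCCc1cc(O)cc(OCc2ccccc2)c1 | intermediate (not isolated)
7 | 5-pentadecylbenzene-1,3-diol | CCCCCCCCCCCCCCCc1cc(O)cc(O)c1 | intermediate
8 | 2,4-dihydroxy-6-pentadecylphenyl acetate | CCCCCCCCCCCCCCCc1cc(O)cc(O)c1OC(C)=O | target

**Totals**
Total step count: 3. Longest linear sequence: 3 (1 → 4 → 7 → 8).

**Steps most likely to fail, with fallbacks**

Step 3 (the proposed new acetoxylation; highest risk). The risks are:
- attack at C2 between the two hydroxyls instead of C4;
- transfer of the 4-nitrobenzoyloxy group instead of acetoxy;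
- a second oxidation of 8;
- acetyl migration to the neighbouring OH during work-up.

The fallback uses known chemistry, sets out from 7 and comes back at 8. Friedel–Crafts (Nencki) C-acetylation of 7 with AcOH and BF3·OEt2 at 90 °C gives 1-(2,4-dihydroxy-6-pentadecylphenyl)ethan-1-one F1; acylation para to one hydroxyl is the established pattern for 5-alkylresorcinols. Benzylation of both phenols (BnBr, K2CO3, DMF, 70 °C) gives 1-[2,4-bis(benzyloxy)-6-pentadecylphenyl]ethan-1-one F2. Baeyer–Villiger oxidation (mCPBA, NaHCO3, CH2Cl2, rt), in which the electron-rich aryl group migrates, gives 2,4-bis(benzyloxy)-6-pentadecylphenyl acetate F3. Neutral hydrogenolysis (H2, 10% Pd/C, EtOAc, rt) then frees the two phenols without touching the aryl acetate and gives 8.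

Step 2 (one-pot hydrogenation and debenzylation). The risks are poisoning of Pd/C by phosphorus residues from step 1 and stalling at the monobenzyl ether 6. The fallback is metal-free and stepwise; it sets out from 4 and comes back at 7. Diimide reduction (TsNHNH2, NaOAc, DME–H2O, reflux) saturates the alkene to give 5, which is isolated here. Lewis-acid debenzylation with BCl3 and pentamethylbenzene as cation scavenger (CH2Cl2, −78 °C) then gives 7. This fallback makes no compound outside the list (F0).

Step 1 (Wittig olefination; lowest risk). The risks are incomplete ylide formation and difficult removal of triphenylphosphine oxide from the greasy product. The fallback replaces olefination by carbonyl addition and hydrogenolysis; it sets out from 1 and comes back at 7. Addition of commercial n-C14H29MgCl (THF, 0 °C) to 1 gives racemic 1-[3,5-bis(benzyloxy)phenyl]pentadecan-1-ol F4. Hydrogenolysis under acid (H2 4 bar, 10% Pd/C, EtOAc–AcOH, cat. H2SO4, rt) removes the benzylic hydroxyl and both benzyl ethers in one pot to give 7.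

**Further compounds**
F1 | step 3 | 1-(2,4-dihydroxy-6-pentadecylphenyl)ethan-1-one | CCCCCCCCCCCCCCCc1cc(O)cc(O)c1C(C)=O
F2 | step 3 | 1-[2,4-bis(benzyloxy)-6-pentadecylphenyl]ethan-1-one | CCCCCCCCCCCCCCCc1cc(OCc2ccccc2)cc(OCc2ccccc2)c1C(C)=O
F3 | step 3 | 2,4-bis(benzyloxy)-6-pentadecylphenyl acetate | CCCCCCCCCCCCCCCc1cc(OCc2ccccc2)cc(OCc2ccccc2)c1OC(C)=O
F0 | step 2 | none | none
F4 | step 1 | racemic 1-[3,5-bis(benzyloxy)phenyl]pentadecan-1-ol | CCCCCCCCCCCCCCC(O)c1cc(OCc2ccccc2)cc(OCc2ccccc2)c1
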